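## Retrosynthetic overview

1. Feature: ring D, the arene whose OH sits ortho to the A–D biaryl bond, is substituted only at three neighbouring carbons (C–OH, the biaryl carbon, the carbon carrying the CH2CH2 bridge to ring C). Its other three carbons are adjacent CH groups, so the six ring atoms map onto the chain Cα(H2, on ring A)–C1(=O)–C2H2–C3H2–C4H2–C5(=O), with C6 and C7 as the bridge to ring C.
2. Target 20 ⇐ O-demethylation ⇐ phenol 19 ⇐ dehydrogenation of cyclohexenone 17 ⇐ transannular aldol condensation of the 20-membered 1,5-diketone 15. The aldol makes the Cα–C5 bond, which joins the biaryl carbon to the bridge-bearing carbon of ring D.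
3. 15 ⇐ double oxidation and hydrogenation ⇐ ring-closing metathesis (C3=C4) of the open diene-diol 12.
4. 12 ⇐ allylboration and vinyl Grignard addition at two aldehydes unmasked one after the other ⇐ bibenzyl bromide 7 ⇐ Horner–Wadsworth–Emmons/diimide (A–B bridge) and Ullmann coupling (B–O–C ether).
5. Ring order: A, B and C are bought; the 20-membered ring forms in step 10; carbocycle D forms in step 13 with contraction to the 16-membered ring; D becomes aromatic in step 14.

Key step: step 13

Remark: the target SMILES carries no stereodescriptor, so the A–D axis is treated as undefined. The carbinol centres of 10–14 and the two centres of 16 arise as stereoisomer mixtures, are drawn without configuration, and are all destroyed by step 13.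

## Route

Step 1
Reactants: 1 methyl 3-(4-hydroxyphenyl)propanoate; 2 3-bromo-4-methoxybenzaldehyde
Product: 3 methyl 3-[4-(5-formyl-2-methoxyphenoxy)phenyl]propanoate
Conditions: CuI (10 mol %), N,N-dimethylglycine (30 mol %), Cs2CO3, dioxane, 90 °C
Reagents that add atoms: none
Why: Ligand-accelerated Ullmann diaryl ether coupling: the caesium phenoxide of 1 replaces the bromide of 2 at a temperature at which an ortho-methoxy aryl bromide still reacts, while the aldehyde and the methyl ester are untouched in the dry medium.

Step 2
Reactants: 4 2-bromo-5-methoxybenzyl bromide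
Product: 5 diethyl (2-bromo-5-methoxybenzyl)phosphonate
Conditions: P(OEt)3, neat, 140 °C
Reagents that add atoms: triethyl phosphite, CCOP(OCC)OCC
Why: Michaelis–Arbuzov reaction: phosphorus attacks only the benzylic C–Br bond by SN2 and bromide then dealkylates the phosphonium ion, the aryl C–Br bond being inert without a metal catalyst.

Step 3
Reactants: 5 diethyl (2-bromo-5-methoxybenzyl)phosphonate; 3 methyl 3-[4-(5-formyl-2-methoxyphenoxy)phenyl]propanoate
Product: 6 methyl 3-[4-(5-[(E)-2-(2-bromo-5-methoxyphenyl)ethenyl]-2-methoxyphenoxy)phenyl]propanoate
Conditions: NaOMe, DMF, 0 °C → rt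
Reagents that add atoms: none
Why: Horner–Wadsworth–Emmons olefination of a non-enolizable aryl aldehyde with a benzylic phosphonate anion should give the (E)-stilbene, and methoxide as base makes any ester exchange degenerate.

Step 4
Reactants: 6 (E)-stilbene bromide ester
Product: 7 methyl 3-[4-(5-[2-(2-bromo-5-methoxyphenyl)ethyl]-2-methoxyphenoxy)phenyl]propanoate
Conditions: TsNHNH2, NaOAc, DME/H2O, reflux
Reagents that add atoms: none
Why: Diimide reduction: diazene released from the sulfonyl hydrazide transfers two hydrogen atoms to the C=C bond in a concerted syn fashion and cannot touch the aryl C–Br bond, which hydrogenation over palladium would cleave.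

Step 5
Reactants: 7 bibenzyl bromide ester
Product: 8 methyl 3-{4-[5-(2-{2-[(E)-2-ethoxyethenyl]-5-methoxyphenyl}ethyl)-2-methoxyphenoxy]phenyl}propanoate
Conditions: (E)-EtOCH=CH-Bpin, Pd(OAc)2 (3 mol %), SPhos (6 mol %), K3PO4, THF/H2O 10:1, 65 °C
Reagents that add atoms: (E)-2-(2-ethoxyvinyl)-4,4,5,5-tetramethyl-1,3,2-dioxaborolane, CCO/C=C/B1OC(C)(C)C(C)(C)O1
Why: Suzuki–Miyaura coupling: the bulky electron-rich biaryl phosphine allows oxidative addition of the electron-rich ortho-substituted bromide, and the aryl–carbon bond that will end as the crowded biaryl bond is made here as an unhindered aryl–vinyl bond.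

Step 6
Reactants: 8 aryl enol ether
Product: 9 methyl 3-{4-[2-methoxy-5-(2-[5-methoxy-2-(2-oxoethyl)phenyl]ethyl)phenoxy]phenyl}propanoate
Conditions: 2 M HCl, THF, rt → 40 °C
Reagents that add atoms: water, O
Why: Acid-catalysed enol ether hydrolysis: protonation at the aryl-bearing carbon, addition of water to the oxocarbenium ion and loss of ethanol give the arylacetaldehyde, which is used without storage, while the methyl ester is stable to dilute acid at this temperature.

Step 7
Reactants: 9 arylacetaldehyde ester
Product: 10 methyl 3-{4-[5-(2-[2-(2-hydroxypent-4-en-1-yl)-5-methoxyphenyl]ethyl)-2-methoxyphenoxy]phenyl}propanoate (racemic)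
Conditions: allyl-Bpin, toluene, rt; aqueous work-up
Reagents that add atoms: allylboronic acid pinacol ester, C=CCB1OC(C)(C)C(C)(C)O1
Why: Allylboration through a closed six-membered transition state runs under neutral conditions, so the enolizable arylacetaldehyde is not deprotonated and the ester is not attacked; the new carbinol centre C1 is racemic and is erased in step 12.

Step 8
Reactants: 10 homoallylic alcohol ester
Product: 11 3-{4-[5-(2-[2-(2-hydroxypent-4-en-1-yl)-5-methoxyphenyl]ethyl)-2-methoxyphenoxy]phenyl}propanal
Conditions: i-Bu2AlH (2.2 equiv), CH2Cl2, −78 °C; then aq potassium sodium tartrate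
Reagents that add atoms: none
Why: Partial ester reduction: after the first equivalent is consumed by the hydroxyl group, hydride addition at −78 °C stops at the tetrahedral aluminium hemiacetal, which releases the aldehyde only on work-up.

Step 9
Reactants: 11 hydroxy aldehyde
Product: 12 open diene-diol, 1-[2-(2-{3-[4-(3-hydroxypent-4-en-1-yl)phenoxy]-4-methoxyphenyl}ethyl)-4-methoxyphenyl]pent-4-en-2-ol (diastereomer mixture)
Conditions: CH2=CHMgBr (3 equiv), THF, −78 → 0 °C; then aq NH4Cl
Reagents that add atoms: vinylmagnesium bromide, C=C[Mg]Br
Why: Grignard 1,2-addition to an unhindered aliphatic aldehyde, with one extra equivalent for the free hydroxyl group; the new carbinol centre C5 forms without control relative to the remote C1, and both centres are erased in step 12.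

Step 10
Reactants: 12 open diene-diol
Product: 13 20-membered macrocyclic ene-diol, chain ring C–CH2CH2–CH(OH)–CH=CH–CH2–CH(OH)–CH2–ring A (mainly E expected, either geometry serves)
Conditions: second-generation Grubbs catalyst RuCl2(=CHPh)(PCy3)(SIMes) (2 × 5 mol %), 1,4-benzoquinone (10 mol %), CH2Cl2, 1 mM, slow addition, 40 °C
Reagents that add atoms: none
Why: Ring-closing metathesis of two monosubstituted terminal alkenes, driven by loss of ethene and kept intramolecular by high dilution; no small ring can form because the stilbene double bond is already saturated, and benzoquinone holds back ruthenium hydride isomerization of the allylic alcohol.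

Step 11
Reactants: 13 macrocyclic ene-diol
Product: 14 20-membered macrocyclic 1,5-diol
Conditions: H2 (1 atm), Pd/C, EtOAc, rt
Reagents that add atoms: none
Why: Heterogeneous catalytic hydrogenation of the single disubstituted alkene, with no halide or benzyl ether left to suffer hydrogenolysis; any isomerization of the allylic alcohol to the C5 ketone is harmless, since step 12 leads to the same diketone.

Step 12
Reactants: 14 macrocyclic 1,5-diol
Product: 15 20-membered macrocyclic 1,5-diketone, chain ring A–CH2–C(=O)–(CH2)3–C(=O)–CH2CH2–ring C
Conditions: Dess–Martin periodinane (3 equiv), NaHCO3, CH2Cl2, 0 °C → rt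
Reagents that add atoms: none
Why: Dess–Martin oxidation turns both secondary alcohols into ketones under buffered, practically neutral conditions, so that the aldol-prone 1,5-diketone is not enolized before step 13.

Step 13
Reactants: 15 20-membered macrocyclic 1,5-diketone
Product: 17 macrocyclic 2-aryl-3-alkylcyclohex-2-enone (16-membered ring; ring A on the enone α carbon and the bridge to ring C on the β carbon), via aldol adduct 16 (not isolated)
Conditions: KOH (3 equiv), degassed EtOH, 3 mM, Ar, rt → 60 °C
Reagents that add atoms: none
Why: Ethanolic hydroxide reversibly deprotonates 15 at Cα, the only α position flanked by both a carbonyl group and an arene (ring A) and therefore several pK units more acidic than C2, C4 or C6; the conjugated enolate adds through Cα to the C5 ketone across the ring to give aldol 16, and E1cB loss of water through the still doubly activated Cα–H gives the tetrasubstituted enone 17. The closest known reaction type is the base-mediated aldol condensation of 1-aryl-2,6-diones to 2-aryl-3-alkylcyclohex-2-enones (the closing half of a Robinson annulation), whose transannular version is established for macrocyclic 1,5-diones that collapse to ring-fused cyclohexenones. The one ring closed, carbocycle D, forms in the favoured 6-(enolendo)-exo-trig mode, since both enolate carbons Cα and C1 end up inside the new ring and the C5=O bond is exocyclic to it, and the new Cα–C5 bond cuts the macrocycle from 20 to 16 members. No stereocentre remains, because the two centres of 16 (Cα and C5) are flattened by the dehydration. The selectivity needed is Cα→C5 against C6→C1, the only other six-membered closure (C2 and C4 could only give four-membered rings); that rival would also leave a 16-membered ring, so ring size does not decide, and the outcome rests on the much larger share of the aryl-conjugated enolate, on reversible aldol addition and on the faster, practically irreversible dehydration of 16. High dilution and exclusion of oxygen keep intermolecular aldol reaction and autoxidation of the benzylic enolate down.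

Step 14
Reactants: 17 macrocyclic cyclohexenone
Product: 19 dimethyl ether of the target (free OH on ring D and OMe on rings A and B), via cross-conjugated dienone 18 (not isolated)
Conditions: Pd(OCOCF3)2 (5 mol %), 2-(dimethylamino)pyridine (10 mol %), TsOH (20 mol %), O2 (1 atm), DMSO, 80 °C
Reagents that add atoms: none
Why: Palladium-catalysed aerobic dehydrogenation: the divalent palladium enolate formed at the only free α position (the ring D CH2 next to C=O) undergoes β-hydride elimination to dienone 18, which tautomerizes to the phenol, and oxygen returns zerovalent palladium to the divalent state.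

Step 15
Reactants: 19 dimethyl ether of the target
Product: 20 target
Conditions: BBr3 (6 equiv), CH2Cl2, −78 °C → rt; then H2O
Reagents that add atoms: none
Why: Lewis acid ether cleavage: BBr3 binds each methoxy oxygen and bromide removes the methyl group by SN2, whereas the diaryl ether has no sp3 carbon to attack and survives.

## Compound list

1 | methyl 3-(4-hydroxyphenyl)propanoate | COC(=O)CCc1ccc(O)cc1 | starting material
2 | 3-bromo-4-methoxybenzaldehyde | COc1ccc(C=O)cc1Br | starting material
3 | methyl 3-[4-(5-formyl-2-methoxyphenoxy)phenyl]propanoate | COC(=O)CCc1ccc(Oc2cc(C=O)ccc2OC)cc1 | intermediate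
4 | 2-bromo-5-methoxybenzyl bromide | COc1ccc(Br)c(CBr)c1 | starting material
5 | diethyl (2-bromo-5-methoxybenzyl)phosphonate | CCOP(=O)(Cc1cc(OC)ccc1Br)OCC | intermediate
6 | (E)-stilbene bromide ester | COC(=O)CCc1ccc(Oc2cc(/C=C/c3cc(OC)ccc3Br)ccc2OC)cc1 | intermediate
7 | bibenzyl bromide ester | COC(=O)CCc1ccc(Oc2cc(CCc3cc(OC)ccc3Br)ccc2OC)cc1 | intermediate
8 | (E)-2-ethoxyethenyl arene ester | COC(=O)CCc1ccc(Oc2cc(CCc3cc(OC)ccc3/C=C/OCC)ccc2OC)cc1 | intermediate
9 | arylacetaldehyde ester | COC(=O)CCc1ccc(Oc2cc(CCc3cc(OC)ccc3CC=O)ccc2OC)cc1 | intermediate
10 | homoallylic alcohol ester (racemic) | COC(=O)CCc1ccc(Oc2cc(CCc3cc(OC)ccc3CC(O)CC=C)ccc2OC)cc1 | intermediate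
11 | hydroxy aldehyde (racemic) | O=CCCc1ccc(Oc2cc(CCc3cc(OC)ccc3CC(O)CC=C)ccc2OC)cc1 | intermediate
12 | open diene-diol (diastereomer mixture) | C=CC(O)CCc1ccc(Oc2cc(CCc3cc(OC)ccc3CC(O)CC=C)ccc2OC)cc1 | intermediate
13 | 20-membered macrocyclic ene-diol (drawn E, diastereomer mixture) | COc1ccc2c(c1)CCc1ccc(OC)c(c1)Oc1ccc(cc1)CCC(O)/C=C/CC(O)C2 | intermediate
14 | 20-membered macrocyclic 1,5-diol (diastereomer mixture) | COc1ccc2c(c1)CCc1ccc(OC)c(c1)Oc1ccc(cc1)CCC(O)CCCC(O)C2 | intermediate
15 | 20-membered macrocyclic 1,5-diketone | COc1ccc2c(c1)CCc1ccc(OC)c(c1)Oc1ccc(cc1)CCC(=O)CCCC(=O)C2 | intermediate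
16 | transannular aldol adduct, 3-hydroxy-2-aryl-3-alkylcyclohexanone (not isolated, configuration undefined) | COc1ccc2c(c1)CCc1ccc(OC)c(c1)Oc1ccc(cc1)CCC1(O)C2C(=O)CCC1 | intermediate
17 | macrocyclic 2-aryl-3-alkylcyclohex-2-enone (16-membered ring) | COc1ccc2c(c1)CCc1ccc(OC)c(c1)Oc1ccc(cc1)CCC1=C2C(=O)CCC1 | intermediate
18 | cross-conjugated cyclohexa-2,5-dienone (not isolated) | COc1ccc2c(c1)CCc1ccc(OC)c(c1)Oc1ccc(cc1)CCC1=C2C(=O)C=CC1 | intermediate
19 | dimethyl ether of the target (ring D phenol) | COc1ccc2c(c1)CCc1ccc(OC)c(c1)Oc1ccc(cc1)CCc1cccc(O)c1-2 | intermediate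
20 | target | Oc1ccc2c(c1)CCc1ccc(O)c(c1)Oc1ccc(cc1)CCc1cccc(O)c1-2 | target

## Step count

Total step count: 15.
Longest linear sequence: 14 (steps 1 and 3–15; the branch through step 2 is equally long).

## Steps most likely to fail

**Step 13 (transannular aldol condensation).**
- What may go wrong: enolization and closure through C6 instead of Cα. The aldol addition may also reverse before water is lost, because contraction from 20 to 16 ring members builds strain, so that slow intermolecular condensation takes over.
- Fallback: fix the nucleophile before the C–C bond is made and separate addition from dehydration.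
- Setting out from 15, soft enolization with TMSOTf (1 equiv) and Et3N in CH2Cl2 at 0 °C should silylate only the more acidic benzyl ketone. This gives the ring A conjugated (Z)-trimethylsilyl enol ether F1.
- TiCl4 in CH2Cl2 at −78 °C under high dilution then triggers an intramolecular Mukaiyama aldol addition onto the C5 ketone. The titanium aldolate chelate blocks the retro-aldol path, so aldol 16 is now isolated.
- Catalytic TsOH in toluene at 80 °C removes water toward the conjugated position, and the sequence comes back to the route at 17.

**Step 10 (ring-closing metathesis).**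
- What may go wrong: intermolecular metathesis to dimers and oligomers despite dilution, or isomerization of the allylic alcohol terminus before ring closure.
- Fallback: close the same ring by forming the C4–C5 bond in a Nozaki–Hiyama–Kishi reaction.
- Setting out from 9, allenylboronic acid pinacol ester in toluene should give the homopropargylic alcohol F2.
- Hydrozirconation with Cp2ZrHCl (2.5 equiv, THF) followed by I2 gives the (E)-vinyl iodide F3.
- i-Bu2AlH (2.2 equiv, CH2Cl2, −78 °C) reduces the ester to the iodo aldehyde F4.
- CrCl2 with catalytic NiCl2 in DMSO/THF at high dilution adds the alkenylchromium species to the aldehyde. The sequence comes back to the route at 13, as its E isomer.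

**Step 14 (aerobic dehydrogenation).**
- What may go wrong: slow palladation of the hindered tetrasubstituted enone, with decay of the catalyst to palladium black, or competing oxidation at the benzylic bridge positions.
- Fallback: introduce the second double bond by stoichiometric enolate chemistry.
- Setting out from 17, kinetic deprotonation with LiN(i-Pr)2 in THF at −78 °C occurs at the ring D CH2 next to the carbonyl group. Trapping with PhSeCl gives the 6-(phenylselanyl)cyclohexenone F5.
- H2O2 in CH2Cl2/pyridine at 0 °C oxidizes it to the selenoxide F6, which undergoes syn elimination to dienone 18.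
- Tautomerization of 18 brings the sequence back to the route at 19.

## Further compounds

F1 | step 13 | ring A conjugated (Z)-trimethylsilyl enol ether of diketone 15 | C[Si](C)(C)O/C1=C\c2ccc(OC)cc2CCc2ccc(OC)c(c2)Oc2ccc(cc2)CCC(=O)CCC1
F2 | step 10 | homopropargylic alcohol ester (racemic) | COC(=O)CCc1ccc(Oc2cc(CCc3cc(OC)ccc3CC(O)CC#C)ccc2OC)cc1
F3 | step 10 | (E)-vinyl iodide ester (racemic) | COC(=O)CCc1ccc(Oc2cc(CCc3cc(OC)ccc3CC(O)C/C=C/I)ccc2OC)cc1
F4 | step 10 | (E)-iodo aldehyde (racemic) | O=CCCc1ccc(Oc2cc(CCc3cc(OC)ccc3CC(O)C/C=C/I)ccc2OC)cc1
F5 | step 14 | 6-(phenylselanyl)cyclohexenone derived from 17 (racemic) | COc1ccc2c(c1)CCc1ccc(OC)c(c1)Oc1ccc(cc1)CCC1=C2C(=O)C([Se]c3ccccc3)CC1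
F6 | step 14 | selenoxide of F5 (configuration undefined) | COc1ccc2c(c1)CCc1ccc(OC)c(c1)Oc1ccc(cc1)CCC1=C2C(=O)C([Se](=O)c3ccccc3)CC1
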